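**Plan**
- Cuts: (i) the butenolide acyl C2–O1 bond and C3=C4 (lactonisation, Z-selective HWE). (ii) In the linker, the alkene C–CH3 bond and the bond from the alkene CH to the CH2CH2 tether on chromene C2. (iii) Chromene O1–C2 (allylic etherification) and C3=C4 (dehydrogenation).
- Enabling feature: the E-trisubstituted linker alkene has its methyl-bearing carbon next to the CH2 on lactone C5 and its CH carbon two carbons from chromene C2. It is the syn-methylmetalation product of a terminal homopropargylic alkyne, so one flask makes both bonds.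
- Forward order: the benzopyran ring closes first (6-exo Pd-allyl etherification, then DDQ to the 2H-chromene). The chain is joined in step 14 with no ring closure, and the butenolide closes last.
- Stereochemistry: lactone C5 (R) comes from (S)-glycidol and chromene C2 (S) from the chiral Pd catalyst of step 10. The E-alkene comes from syn-carbometalation with retention, and the Z-enoate from an Ando-type HWE.
- Protecting groups: C5–O as TBS, the future C4 as a PMB-protected CH2OH, the phenol as TIPS (it must pass aqueous base in steps 8 and 11). Both silyl groups fall together at the end.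

Key step: step 14

Assumption: for the Z-configured carbonate 14 the (S,S)-ligand is taken to give (R)-15. The sense has to be confirmed on a crystalline derivative of 17, and the equally available (R,R)-ligand is used if it proves opposite.

**Step 1**
Reactants: 1 (S)-glycidol
Product: 2 (R)-2-{[(4-methoxybenzyl)oxy]methyl}oxirane
Conditions: NaH, PMBCl, TBAI (cat.), DMF, 0 °C → rt
Reagents that add atoms: 4-methoxybenzyl chloride, COc1ccc(CCl)cc1
Why: Williamson etherification of the primary alkoxide leaves the bonds at the stereocentre untouched (a Payne shift in glycidol is degenerate and returns the same enantiomer), so only the CIP descriptor changes from S to R.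

**Step 2**
Reactants: 2 (R)-2-{[(4-methoxybenzyl)oxy]methyl}oxirane
Product: 3 (R)-1-[(4-methoxybenzyl)oxy]pent-4-yn-2-ol
Conditions: LiC≡CH·ethylenediamine, DMSO, 0 °C → rt; H2O quench
Reagents that add atoms: lithium acetylide–ethylenediamine complex, [Li+].[C-]#C.NCCN
Why: SN2 opening of the terminal epoxide at its unsubstituted carbon by lithium acetylide is the standard route to homopropargylic alcohols and leaves the carbinol centre (future lactone C5) untouched.

**Step 3**
Reactants: 3 (R)-1-[(4-methoxybenzyl)oxy]pent-4-yn-2-ol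
Product: 4 (R)-tert-butyl({1-[(4-methoxybenzyl)oxy]pent-4-yn-2-yl}oxy)dimethylsilane
Conditions: TBSCl, imidazole, DMF, rt
Reagents that add atoms: tert-butyldimethylsilyl chloride, CC(C)(C)[Si](C)(C)Cl
Why: Imidazole-promoted silylation of a secondary alcohol gives a TBS ether that tolerates AlMe3, DDQ and the HWE base and is removed by fluoride at the end.

**Step 4**
Reactants: 5 2-methylhydroquinone
Product: 6 2-methyl-4-[(triisopropylsilyl)oxy]phenol
Conditions: TIPSCl (1.0 equiv), imidazole, DMF, 0 °C → rt
Reagents that add atoms: triisopropylsilyl chloride, CC(C)[Si](Cl)(C(C)C)C(C)C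
Why: Monosilylation under steric control, in which the bulky chlorosilane reacts at the 4-OH (no ortho substituent) rather than at the OH flanked by the methyl group.

**Step 5**
Reactants: 6 2-methyl-4-[(triisopropylsilyl)oxy]phenol
Product: 7 2-hydroxy-3-methyl-5-[(triisopropylsilyl)oxy]benzaldehyde
Conditions: MgCl2, Et3N, (CH2O)n, MeCN, reflux; 1 M HCl work-up
Reagents that add atoms: paraformaldehyde (as formaldehyde), C=O
Why: In the magnesium-mediated ortho-formylation (Casnati–Skattebøl) the magnesium phenoxide delivers formaldehyde to the only free ortho position, and a second formaldehyde oxidises the benzylic alkoxide by hydride transfer.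

**Step 6**
Reactants: 7 2-hydroxy-3-methyl-5-[(triisopropylsilyl)oxy]benzaldehyde
Product: 8 2-ethenyl-6-methyl-4-[(triisopropylsilyl)oxy]phenol
Conditions: Ph3PCH3Br (2.4 equiv), NaHMDS (2.3 equiv), THF, 0 °C → rt
Reagents that add atoms: methyltriphenylphosphonium bromide, C[P+](c1ccccc1)(c1ccccc1)c1ccccc1.[Br-]
Why: Wittig methylenation of a salicylaldehyde, in which one equivalent of ylide is consumed by the phenol and the second converts the aldehyde.

**Step 7**
Reactants: 9 but-2-yn-1-ol
Product: 11 (Z)-3-iodobut-2-en-1-ol, via cyclic sodium alkenylaluminate (five-membered 1,2-oxaaluminole, Al on C3) 10 (not isolated)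
Conditions: Red-Al, THF, 0 °C → rt; then I2, THF, −78 → 0 °C
Reagents that add atoms: iodine, II
Why: Hydroxyl-directed trans-hydroalumination of the propargylic alcohol places aluminium on C3 within a five-membered aluminate, and iodinolysis with retention gives only the Z-iodide.

**Step 8**
Reactants: 8 2-ethenyl-6-methyl-4-[(triisopropylsilyl)oxy]phenol; 11 (Z)-3-iodobut-2-en-1-ol
Product: 13 2-[(3Z)-5-hydroxy-3-methylpent-3-en-1-yl]-6-methyl-4-[(triisopropylsilyl)oxy]phenol, via B-(2-arylethyl)-9-BBN O-aryl borinate 12 (not isolated)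
Conditions: 9-BBN (2.3 equiv), THF, 0 °C → rt; then 11, PdCl2(dppf) (5 mol %), 3 M aq K3PO4, DMF, rt
Reagents that add atoms: none
Why: Anti-Markovnikov hydroboration of the styrene is followed by B-alkyl Suzuki–Miyaura coupling with retention of the alkenyl iodide geometry, the phenol being masked in situ as its borinate, which the aqueous base releases again.

**Step 9**
Reactants: 13 2-[(3Z)-5-hydroxy-3-methylpent-3-en-1-yl]-6-methyl-4-[(triisopropylsilyl)oxy]phenol
Product: 14 (2Z)-5-{2-hydroxy-3-methyl-5-[(triisopropylsilyl)oxy]phenyl}-3-methylpent-2-en-1-yl methyl carbonate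
Conditions: ClCO2Me (1.1 equiv), pyridine, CH2Cl2, −20 → 0 °C
Reagents that add atoms: methyl chloroformate, COC(=O)Cl
Why: Chemoselective acylation, because under pyridine the primary allylic alcohol reacts faster than the 2,6-disubstituted phenol, which is not deprotonated.

**Step 10**
Reactants: 14 (2Z)-5-{2-hydroxy-3-methyl-5-[(triisopropylsilyl)oxy]phenyl}-3-methylpent-2-en-1-yl methyl carbonate
Product: 15 (R)-2-ethenyl-2,8-dimethyl-6-[(triisopropylsilyl)oxy]chromane
Conditions: Pd2(dba)3·CHCl3 (2 mol %), (S,S)-DACH-phenyl Trost ligand (6 mol %), AcOH (1 equiv), CH2Cl2, rt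
Reagents that add atoms: none
Why: In this intramolecular O-alkylation form of the Trost asymmetric allylic alkylation, ionisation of the carbonate gives interconverting π-allylpalladium diastereomers and the phenol closes the ring 6-exo at the more substituted allyl terminus inside the chiral pocket of the ligand, which selects the alkene face and sets C2 as R (the same spatial arrangement as S-C2 of the chromene), a cyclisation established for Z-trisubstituted phenol allyl carbonates with acetic acid as additive.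

**Step 11**
Reactants: 15 (R)-2-ethenyl-2,8-dimethyl-6-[(triisopropylsilyl)oxy]chromane
Product: 17 2-{(R)-2,8-dimethyl-6-[(triisopropylsilyl)oxy]chroman-2-yl}ethanol, via B-[2-(chroman-2-yl)ethyl]-9-BBN 16 (not isolated)
Conditions: 9-BBN, THF, rt; then aq NaOH, H2O2, 0 °C → rt
Reagents that add atoms: hydrogen peroxide, OO
Why: In the Brown hydroboration–oxidation 9-BBN places boron on the terminal carbon of the monosubstituted alkene and oxidation gives the primary alcohol without involving C2.

**Step 12**
Reactants: 17 2-{(R)-2,8-dimethyl-6-[(triisopropylsilyl)oxy]chroman-2-yl}ethanol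
Product: 18 (R)-2-(2-iodoethyl)-2,8-dimethyl-6-[(triisopropylsilyl)oxy]chromane
Conditions: I2, PPh3, imidazole, CH2Cl2, 0 °C → rt, dark
Reagents that add atoms: iodine, II
Why: Appel-type iodination (Garegg–Samuelsson conditions), in which iodide displaces the alkoxyphosphonium group by SN2 at the primary carbon.

**Step 13**
Reactants: 18 (R)-2-(2-iodoethyl)-2,8-dimethyl-6-[(triisopropylsilyl)oxy]chromane
Product: 19 (S)-2-(2-iodoethyl)-2,8-dimethyl-6-[(triisopropylsilyl)oxy]-2H-chromene
Conditions: DDQ (1.5 equiv), benzene, reflux, dark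
Reagents that add atoms: none
Why: In the DDQ dehydrogenation of a chroman, hydride abstraction from C4 gives a secondary benzylic cation stabilised by O1 through C8a and proton loss from C3 gives the 2H-chromene, while quaternary C2 is untouched and its descriptor changes to S only because C3 now outranks the side chain.

**Step 14**
Reactants: 4 (R)-tert-butyl({1-[(4-methoxybenzyl)oxy]pent-4-yn-2-yl}oxy)dimethylsilane; 19 (S)-2-(2-iodoethyl)-2,8-dimethyl-6-[(triisopropylsilyl)oxy]-2H-chromene
Product: 22 coupled (R,E,S)-alkene with C5–OTBS, CH2OPMB and the 6-OTIPS chromene, via (E)-alkenyldimethylalane 20 (not isolated), via (E)-alkenylzinc bromide 21 (not isolated)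
Conditions: 4 (1.5 equiv), AlMe3 (3 equiv), Cp2ZrCl2 (0.25 equiv), CH2Cl2, 0 °C → rt; volatiles removed in vacuo; ZnBr2 (1.5 equiv), THF, 0 °C; then 19, Pd2(dba)3 (2.5 mol %), PCyp3 (10 mol %), N-methylimidazole, THF/NMP, 60 °C, dark
Reagents that add atoms: trimethylaluminium, C[Al](C)C
Why: The Zr/Al methyl species adds methyl and metal syn across the terminal alkyne of 4, methyl to the internal and metal to the terminal carbon, giving E-alane 20, which after removal of excess AlMe3 passes its alkenyl group to zinc with retention (21). Electron-rich Pd(0)/PCyp3 inserts into the primary C–I bond of 19 by SN2-type oxidative addition, and transmetalation followed by reductive elimination forms the sp2–sp3 bond with retention of geometry. The closest known reaction types are the zirconium-catalysed carboalumination/zinc-assisted palladium cross-coupling (Negishi) and the Negishi coupling of alkenylzinc halides with unactivated primary alkyl iodides under the trialkylphosphine/N-methylimidazole protocol. No ring closes and no stereocentre is formed; C5 and C2 are spectators, and the only new stereoelement, the E-alkene, is fixed by syn addition plus double retention. The step needs regioselective carbometalation (secured by the terminal alkyne with an unbranched propargylic CH2), reductive elimination faster than β-hydride elimination (bulky donor phosphine), and alkenyl rather than methyl transfer (AlMe3 stripped off, the sp2 group migrates faster). Because the halide lies two carbons from C2, no metal ever sits β to the aryloxy group, and the chromene C3=C4 could only be reached by unfavourable 4-exo or 5-endo carbopalladation.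

**Step 15**
Reactants: 23 ethyl 2-[bis(2-methylphenoxy)phosphoryl]acetate; 24 5-bromo-2-methylpent-2-ene
Product: 25 ethyl 2-[bis(2-methylphenoxy)phosphoryl]-6-methylhept-5-enoate (racemic at C2)
Conditions: NaH, DMSO, rt; then 24, 50 °C
Reagents that add atoms: none
Why: SN2 alkylation of the stabilised phosphonoacetate anion with a primary bromide is the established access to α-substituted diaryl phosphonoacetates.

**Step 16**
Reactants: 22 coupled (R,E,S)-alkene with C5–OTBS, CH2OPMB and the 6-OTIPS chromene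
Product: 26 (R,E)-2-(TBSO)-4-methyl-7-[(S)-chromen-2-yl]hept-4-en-1-ol (primary alcohol)
Conditions: DDQ, CH2Cl2/pH 7 buffer (10:1), 0 °C
Reagents that add atoms: none
Why: Oxidative PMB cleavage with DDQ proceeds through the p-methoxybenzyl oxocarbenium ion and its hydrolysis, while the chromene has no hydride at C2 to lose and has already passed hotter DDQ in step 13.

**Step 17**
Reactants: 26 (R,E)-2-(TBSO)-4-methyl-7-[(S)-chromen-2-yl]hept-4-en-1-ol
Product: 27 (R,E)-2-(TBSO)-4-methyl-7-[(S)-chromen-2-yl]hept-4-enal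
Conditions: Dess–Martin periodinane, NaHCO3, CH2Cl2, 0 °C → rt
Reagents that add atoms: none
Why: Buffered Dess–Martin oxidation is neutral enough not to epimerise the α-silyloxy aldehyde and leaves alkenes and silyl ethers alone.

**Step 18**
Reactants: 27 (R,E)-2-(TBSO)-4-methyl-7-[(S)-chromen-2-yl]hept-4-enal; 25 ethyl 2-[bis(2-methylphenoxy)phosphoryl]-6-methylhept-5-enoate
Product: 28 ethyl (2Z,4R,6E)-4-(TBSO)-6-methyl-2-(4-methylpent-3-enyl)-9-[(S)-chromen-2-yl]nona-2,6-dienoate
Conditions: 25, NaH, THF, 0 °C; then 27, −78 → 0 °C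
Reagents that add atoms: none
Why: In the Z-selective Horner–Wadsworth–Emmons olefination (Ando variant) the electron-poor aryloxy groups make collapse of the kinetic adduct fast, so the ester ends up cis to C5, and the preformed anion at low temperature spares the α-stereocentre.

**Step 19**
Reactants: 28 ethyl (2Z,4R,6E)-4-(TBSO)-6-methyl-2-(4-methylpent-3-enyl)-9-[(S)-chromen-2-yl]nona-2,6-dienoate
Product: 30 tuberatolide B, via doubly desilylated Z-γ-hydroxy enoate 29 (not isolated)
Conditions: TBAF/AcOH (1:1), THF, 0 °C → rt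
Reagents that add atoms: none
Why: Fluoride cleaves the aryl TIPS and the allylic TBS ether, and the freed C5 hydroxyl, held cis to the ester, closes the five-membered lactone by 5-exo-trig acyl substitution with loss of ethanol, while the acetic acid buffer suppresses γ-deprotonation of the butenolide so that C5 is kept.

**Compound list**

| No. | Name | SMILES | Role |
|---|---|---|---|
| 1 | (S)-glycidol | OC[C@H]1CO1 | starting material |
| 2 | (R)-2-{[(4-methoxybenzyl)oxy]methyl}oxirane | COc1ccc(COC[C@H]2CO2)cc1 | intermediate |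
| 3 | (R)-1-[(4-methoxybenzyl)oxy]pent-4-yn-2-ol | COc1ccc(COC[C@@H](CC#C)O)cc1 | intermediate |
| 4 | (R)-tert-butyl({1-[(4-methoxybenzyl)oxy]pent-4-yn-2-yl}oxy)dimethylsilane | COc1ccc(COC[C@@H](CC#C)O[Si](C)(C)C(C)(C)C)cc1 | intermediate |
| 5 | 2-methylhydroquinone | Cc1cc(O)ccc1O | starting material |
| 6 | 2-methyl-4-[(triisopropylsilyl)oxy]phenol | Cc1cc(O[Si](C(C)C)(C(C)C)C(C)C)ccc1O | intermediate |
| 7 | 2-hydroxy-3-methyl-5-[(triisopropylsilyl)oxy]benzaldehyde | Cc1cc(O[Si](C(C)C)(C(C)C)C(C)C)cc(C=O)c1O | intermediate |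
| 8 | 2-ethenyl-6-methyl-4-[(triisopropylsilyl)oxy]phenol | Cc1cc(O[Si](C(C)C)(C(C)C)C(C)C)cc(C=C)c1O | intermediate |
| 9 | but-2-yn-1-ol | CC#CCO | starting material |
| 10 | sodium 2,2-bis(2-methoxyethoxy)-3-methyl-2,5-dihydro-1,2-oxaaluminol-2-uide | CC1=CCO[Al-]1(OCCOC)OCCOC.[Na+] | intermediate |
| 11 | (Z)-3-iodobut-2-en-1-ol | C/C(I)=C/CO | intermediate |
| 12 | B-{2-[2-(9-BBN-oxy)-3-methyl-5-(triisopropylsilyloxy)phenyl]ethyl}-9-BBN | Cc1cc(O[Si](C(C)C)(C(C)C)C(C)C)cc(CCB2C3CCCC2CCC3)c1OB1C2CCCC1CCC2 | intermediate |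
| 13 | 2-[(3Z)-5-hydroxy-3-methylpent-3-en-1-yl]-6-methyl-4-[(triisopropylsilyl)oxy]phenol | C/C(CCc1cc(O[Si](C(C)C)(C(C)C)C(C)C)cc(C)c1O)=C/CO | intermediate |
| 14 | (2Z)-5-{2-hydroxy-3-methyl-5-[(triisopropylsilyl)oxy]phenyl}-3-methylpent-2-en-1-yl methyl carbonate | C/C(CCc1cc(O[Si](C(C)C)(C(C)C)C(C)C)cc(C)c1O)=C/COC(=O)OC | intermediate |
| 15 | (R)-2-ethenyl-2,8-dimethyl-6-[(triisopropylsilyl)oxy]chromane | C=C[C@@]1(C)CCc2cc(O[Si](C(C)C)(C(C)C)C(C)C)cc(C)c2O1 | intermediate |
| 16 | B-{2-[(S)-2,8-dimethyl-6-(triisopropylsilyloxy)chroman-2-yl]ethyl}-9-BBN | B1(C2CCCC1CCC2)CC[C@@]3(C)CCc4cc(O[Si](C(C)C)(C(C)C)C(C)C)cc(C)c4O3 | intermediate |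
| 17 | 2-{(R)-2,8-dimethyl-6-[(triisopropylsilyl)oxy]chroman-2-yl}ethanol | OCC[C@@]1(C)CCc2cc(O[Si](C(C)C)(C(C)C)C(C)C)cc(C)c2O1 | intermediate |
| 18 | (R)-2-(2-iodoethyl)-2,8-dimethyl-6-[(triisopropylsilyl)oxy]chromane | ICC[C@@]1(C)CCc2cc(O[Si](C(C)C)(C(C)C)C(C)C)cc(C)c2O1 | intermediate |
| 19 | (S)-2-(2-iodoethyl)-2,8-dimethyl-6-[(triisopropylsilyl)oxy]-2H-chromene | ICC[C@@]1(C)C=Cc2cc(O[Si](C(C)C)(C(C)C)C(C)C)cc(C)c2O1 | intermediate |
| 20 | (R,E)-[4-(TBSO)-5-(4-methoxybenzyloxy)-2-methylpent-1-enyl]dimethylalane | COc1ccc(COC[C@@H](C/C(C)=C/[Al](C)C)O[Si](C)(C)C(C)(C)C)cc1 | intermediate |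
| 21 | (R,E)-[4-(TBSO)-5-(4-methoxybenzyloxy)-2-methylpent-1-enyl]zinc bromide | COc1ccc(COC[C@@H](C/C(C)=C/[Zn]Br)O[Si](C)(C)C(C)(C)C)cc1 | intermediate |
| 22 | (S)-2-[(R,E)-6-(TBSO)-7-(4-methoxybenzyloxy)-4-methylhept-3-enyl]-2,8-dimethyl-6-(triisopropylsilyloxy)-2H-chromene | COc1ccc(COC[C@@H](C/C(C)=C/CC[C@@]2(C)C=Cc3cc(O[Si](C(C)C)(C(C)C)C(C)C)cc(C)c3O2)O[Si](C)(C)C(C)(C)C)cc1 | intermediate |
| 23 | ethyl 2-[bis(2-methylphenoxy)phosphoryl]acetate | CCOC(=O)CP(=O)(Oc1ccccc1C)Oc1ccccc1C | starting material |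
| 24 | 5-bromo-2-methylpent-2-ene | CC(C)=CCCBr | starting material |
| 25 | ethyl 2-[bis(2-methylphenoxy)phosphoryl]-6-methylhept-5-enoate | CCOC(=O)C(CCC=C(C)C)P(=O)(Oc1ccccc1C)Oc1ccccc1C | intermediate |
| 26 | (R,E)-2-(TBSO)-7-[(S)-2,8-dimethyl-6-(triisopropylsilyloxy)-2H-chromen-2-yl]-4-methylhept-4-en-1-ol | OC[C@@H](C/C(C)=C/CC[C@@]1(C)C=Cc2cc(O[Si](C(C)C)(C(C)C)C(C)C)cc(C)c2O1)O[Si](C)(C)C(C)(C)C | intermediate |
| 27 | (R,E)-2-(TBSO)-7-[(S)-2,8-dimethyl-6-(triisopropylsilyloxy)-2H-chromen-2-yl]-4-methylhept-4-enal | O=C[C@@H](C/C(C)=C/CC[C@@]1(C)C=Cc2cc(O[Si](C(C)C)(C(C)C)C(C)C)cc(C)c2O1)O[Si](C)(C)C(C)(C)C | intermediate |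
| 28 | ethyl (2Z,4R,6E)-4-(TBSO)-9-[(S)-2,8-dimethyl-6-(triisopropylsilyloxy)-2H-chromen-2-yl]-6-methyl-2-(4-methylpent-3-enyl)nona-2,6-dienoate | CCOC(=O)/C(CCC=C(C)C)=C\\[C@@H](C/C(C)=C/CC[C@@]1(C)C=Cc2cc(O[Si](C(C)C)(C(C)C)C(C)C)cc(C)c2O1)O[Si](C)(C)C(C)(C)C | intermediate |
| 29 | ethyl (2Z,4R,6E)-4-hydroxy-9-[(S)-6-hydroxy-2,8-dimethyl-2H-chromen-2-yl]-6-methyl-2-(4-methylpent-3-enyl)nona-2,6-dienoate | CCOC(=O)/C(CCC=C(C)C)=C\\[C@@H](C/C(C)=C/CC[C@@]1(C)C=Cc2cc(O)cc(C)c2O1)O | intermediate |
| 30 | tuberatolide B, (R)-5-{(E)-5-[(S)-6-hydroxy-2,8-dimethyl-2H-chromen-2-yl]-2-methylpent-2-en-1-yl}-3-(4-methylpent-3-en-1-yl)furan-2(5H)-one | CC(C)=CCCC1=C[C@@H](C/C(C)=C/CC[C@@]2(C)C=Cc3cc(O)cc(C)c3O2)OC1=O | target |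

In the SMILES of 28 and 29 the bond mark before [C@@H] is a single backslash.

**Step count**
Total: 19 steps. Longest linear sequence: 14 steps (5 → 30 through steps 4–6, 8–14 and 16–19).

**Steps most likely to fail**

**1. Step 14.**
- What may go wrong: β-hydride elimination of the alkylpalladium intermediate, transfer of methyl instead of alkenyl from residual aluminium or zinc species, and slow erosion of C2 by thermal oxa-6π ring opening at the coupling temperature.
- Fallback (sets out from 4 and 19, returns at 22): the polarity of the sp2–sp3 coupling is inverted. Alkyne 4 is methylaluminated as before, and alane 20 is quenched with iodine (THF, −30 °C) to give the (R,E)-alkenyl iodide F1. Iodide 19 is converted with zinc dust/LiCl in THF into the alkylzinc iodide F2, in which zinc is γ to the aryloxy group and cannot expel it. A PdCl2(dppf)-catalysed Negishi alkyl–alkenyl coupling of the two at room temperature gives 22. Oxidative addition then occurs at the sp2 C–I bond, so no β-hydride-bearing alkyl halide has to be activated.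

**2. Step 10.**
- What may go wrong: insufficient or inverted facial selectivity in the ring closure, since the π-allyl diastereomers equilibrate and the outcome rests on relative cyclisation rates.
- Fallback (sets out from 13, returns at 15): the centre is set by reagent control with a predictable sense. Sharpless asymmetric epoxidation of 13 with D-(−)-diisopropyl tartrate (Ti(OiPr)4, TBHP, 4 Å MS, CH2Cl2, −20 °C) gives the (2R,3S)-epoxy alcohol F3. The phenol opens it 6-exo at the tertiary carbon with inversion (cat. CSA, CH2Cl2) to the (R,R)-chroman diol F4. NaIO4 cleavage gives the (R)-chroman-2-carbaldehyde F5, and Wittig methylenation returns 15.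

**3. Step 13.**
- What may go wrong: degradation of the primary iodide on prolonged heating with the oxidant, and therefore incomplete dehydrogenation.
- Fallback (sets out from 15, returns at 19): the ring is dehydrogenated before any heteroatom is placed on the side chain. DDQ in refluxing benzene converts 15 into the (S)-2-ethenyl-2H-chromene F6. 9-BBN then adds chemoselectively to the monosubstituted vinyl group rather than to the conjugated cis-disubstituted C3=C4, giving the B-alkyl-9-BBN adduct F7. Oxidation gives the (S)-chromene ethanol F8, and Appel-type iodination (I2, PPh3, imidazole) gives 19 without the C–I bond ever meeting hot DDQ.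

**Further compounds**
F1 | step 14 | (R,E)-tert-butyl({5-iodo-1-[(4-methoxybenzyl)oxy]-4-methylpent-4-en-2-yl}oxy)dimethylsilane | COc1ccc(COC[C@@H](C/C(C)=C/I)O[Si](C)(C)C(C)(C)C)cc1
F2 | step 14 | {2-[(S)-2,8-dimethyl-6-(triisopropylsilyloxy)-2H-chromen-2-yl]ethyl}zinc iodide | I[Zn]CC[C@@]1(C)C=Cc2cc(O[Si](C(C)C)(C(C)C)C(C)C)cc(C)c2O1
F3 | step 10 | (2R,3S)-2,3-epoxide of 13, 2-{2-[(2S,3R)-3-(hydroxymethyl)-2-methyloxiran-2-yl]ethyl}-6-methyl-4-(triisopropylsilyloxy)phenol | OC[C@H]1O[C@@]1(C)CCc1cc(O[Si](C(C)C)(C(C)C)C(C)C)cc(C)c1O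
F4 | step 10 | (R)-1-[(R)-2,8-dimethyl-6-(triisopropylsilyloxy)chroman-2-yl]ethane-1,2-diol | OC[C@@H](O)[C@@]1(C)CCc2cc(O[Si](C(C)C)(C(C)C)C(C)C)cc(C)c2O1
F5 | step 10 | (R)-2,8-dimethyl-6-(triisopropylsilyloxy)chroman-2-carbaldehyde | O=C[C@@]1(C)CCc2cc(O[Si](C(C)C)(C(C)C)C(C)C)cc(C)c2O1
F6 | step 13 | (S)-2-ethenyl-2,8-dimethyl-6-(triisopropylsilyloxy)-2H-chromene | C=C[C@@]1(C)C=Cc2cc(O[Si](C(C)C)(C(C)C)C(C)C)cc(C)c2O1
F7 | step 13 | B-{2-[(S)-2,8-dimethyl-6-(triisopropylsilyloxy)-2H-chromen-2-yl]ethyl}-9-BBN | B1(C2CCCC1CCC2)CC[C@@]3(C)C=Cc4cc(O[Si](C(C)C)(C(C)C)C(C)C)cc(C)c4O3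
F8 | step 13 | 2-[(S)-2,8-dimethyl-6-(triisopropylsilyloxy)-2H-chromen-2-yl]ethanol | OCC[C@@]1(C)C=Cc2cc(O[Si](C(C)C)(C(C)C)C(C)C)cc(C)c2O1
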